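## Structural features

The target is a 3-arylcoumarin: a benzene ring A fused to an α-pyranone ring C (2H-chromen-2-one), with a 2,4-dihydroxyphenyl ring B joined through the C3–C1' bond. Ring A is pentasubstituted: between the fusion atoms C4a and C8a it carries a free hydroxyl at C5, a 3-methylbut-2-enyl (prenyl) chain at C6, a methoxyl at C7 and a hydrogen at C8. There is no stereocentre and no alkene geometry to set, since the prenyl alkene ends in two identical methyl groups, so the problem is one of regiochemistry only. The fragile groups are the prenyl chain ortho to the free C5 phenol (acid closes it to a dimethylchroman), the lactone (opened by hydroxide) and the electron-rich resorcinol ring B. The real difficulty is ring A: three oxygens of a phloroglucinol pattern must end up as one lactone oxygen, one free phenol and one methyl ether, and the prenyl group must sit at C6 and not at C8 or on oxygen. The key step uses the sequence C5(OH)–C6(prenyl)–C7(OMe)–C8(H), which is exactly the sequence ketene carbonyl carbon, substituted alkyne carbon, alkoxy-bearing alkyne carbon and ketene α-carbon of a vinylketene–ynol ether benzannulation. C8a and C4a come from C6 and C5 of a 2-pyranone that already carries ring B.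

## Logic of the disconnections

**18 back to 17.** The two O–Si bonds on ring B are cut. The ring B phenols have to be inert through acid chloride, diazoketone and ketene chemistry, and their release must spare the prenyl–phenol pair and the lactone. Nothing is gained in skeleton, but the sensitive triphenol is kept apart from all C–C bond formation. The forward step must therefore be a desilylation that is neither acidic nor strongly basic.

**17 back to 8 and 12.** Four bonds are cut: C8–C8a, C5–C6, C7–C8 and C4a–C5, so ring A disappears. The cut is made here because the three contiguous substituents of ring A map directly onto a ketene carbonyl and the two carbons of an alkoxyalkyne. A pentasubstituted benzene is exchanged for a monocyclic lactone and an acyclic eight-carbon alkyne, and both the oxygen differentiation and the prenyl position become matters of connectivity. The forward step must generate a ketene on C6 of the lactone without disturbing the lactone chromophore, unite it with 12 in a single orientation, and close onto C5.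

**8 back to 6 (through 7).** The bond between the ketone carbon and the diazo carbon is cut, a one-carbon homologation of a carboxylic acid. The carboxyl is kept free and not as an ester, because an ester would have to be hydrolysed on a lactone that hydroxide opens and beside aryl silyl ethers that base removes. The forward step needs an acid activation the silyl ethers survive and a non-explosive diazomethane equivalent that acylates faster than it adds to the lactone double bonds.

**6 back to 2 and 5.** The C3–C1' bond is cut. It joins an electron-poor vinylic position to an electron-rich arene, the ideal polarity for a cross-coupling, and the cut divides the molecule into a ring B piece and a lactone piece of similar size. The coupling must tolerate a free carboxyl and two base-labile silyl ethers, so boron is carried as a pinacol ester and the base is kept mild.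

**2 back to 1.** The C3–Br bond is cut. C3 is the innate nucleophilic terminus of the ring-oxygen dienol ether system, so no directing group is needed. The forward step must substitute at C3 and not at C5.

**5 back to 4 and then 3.** The C–B bond is cut, then the two O–Si bonds. Boron is introduced at the bromide by palladium catalysis, because a carbanion at that carbon, ortho to a silyl ether, would pull the silyl group from oxygen to carbon. The forward steps require only exhaustive silylation and a borylation that leaves the silyl ethers alone.

**12 back to 9 and 10 (through 11).** The C2–C3 bond of 12 is cut, between the acetylenic carbon and the allylic CH2, and the methoxyalkyne is traced to 9 by two eliminations. This makes 12 in one flask from two bulk chemicals. The forward step must alkylate at the primary carbon of 10 and must not leave excess strong base in contact with the skipped enyne.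

## Other disconnections considered

**Alternative 1:** The cut is made on an isomeric skeleton. The C3–C1' and O1–C2 bonds of isoflavone A2 are disconnected, leading back to chalcone A1, and the carbonyl is afterwards moved from C4 to C2.
- Forward key step: Tl(NO3)3 in methanol would shift ring B of A1 from the β- to the α-carbon; acid would then close the pyran ring and remove the methoxymethyl ethers to give A2.
- In favour: A1 comes from an aldol condensation of two cheap aromatic pieces. The oxidative aryl shift is long established and is at its best with an electron-rich migrating ring. It needs neither light nor a diazo compound. On precedent this key step is the better of the two.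
- Equal point: the chelated C5 hydroxyl of A2 lets the C7 oxygen be methylated selectively, so on differentiating the ring A oxygens the alternative is the equal of the chosen plan.
- Against: trivalent thallium is needed in stoichiometric amount. A2 has its carbonyl on the wrong carbon, so a reduction at C4 and an oxidation at C2 must follow with three phenols present. The prenyl group is still missing, and placing it at C6 instead of C8 or oxygen is the very problem that 17 solves by construction.
- Comparison: in structure it builds ring C and leaves ring A to late substitution, whereas the chosen plan builds ring A with all five substituents in place. In mechanism a cationic aryl shift stands against a pericyclic cascade whose regiochemistry is fixed by connectivity. In step economy the transposition and the prenylation should make it longer by several steps.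

**Alternative 2:** All four bonds of the lactone ring are cut (C8a–O1, C4a–C4, C3–C4, O1–C2). This gives silylaryl triflate A3, N,N-dimethylformamide A4 as the source of C4, and arylacetate A5.
- Forward key step: CsF would strip the silyl and triflate groups of A3, the strained triple bond would take up the carbonyl of A4, the zinc enolate of A5 would add at C4, the amino group would leave and the phenoxide would lactonize to A6.
- In favour: three components are joined in one operation and ring B arrives without a cross-coupling. The alkoxy group next to the triple bond should send the oxygen to the distal carbon, which is the required orientation.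
- Equal or better points: in convergence and in the number of bonds formed (four) it is the equal of the chosen key step. In operational simplicity (no light, no diazo compound) it is the better.
- Against: A3 is itself a multistep target, a phloroglucinol with three different oxygens and an ortho silyl–triflate pair. Ring A of A6 has no prenyl group; this must be placed at C6 after the benzylic ether is removed, for instance by O-allylation and Claisen rearrangement. The final acidic removal of the methoxymethyl ethers threatens the prenyl–phenol pair.
- Comparison: in structure it again makes ring C and postpones the hardest feature of ring A. In mechanism a polar cascade with one regiochemical decision stands against a pericyclic cascade with one regiochemical decision, a fair match. In step economy the synthesis of A3 and the late prenylation should outweigh the gain of the three-component step.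

**Alternative 3:** Only the C3=C4 double bond is cut, which gives diene A7.
- Forward key step: second-generation Grubbs catalyst RuCl2(CHPh)(PCy3)(H2IMes) would join the vinyl group on C4a with the 2-arylacrylate on O1 and close the lactone ring to A8, with loss of the two terminal CH2 groups.
- In favour: metathesis is neutral and tolerant, and ring B arrives with the acrylate. Mechanistically it is the most predictable of the four key steps, and in that respect the better of the chosen plan.
- Against: a 1,1-disubstituted, electron-poor acrylate carrying an ortho-substituted aryl group is a slow metathesis partner, and the product alkene is trisubstituted. A7 needs a vinyl group between two differently masked oxygens on ring A and an acrylic ester prone to polymerization. The prenyl alkene cannot be present during metathesis, so prenylation is again a late and regiochemically open step.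
- Comparison: in structure one bond is formed against four, and no ring A substituent is set. In mechanism the catalytic cycle is better understood than the photochemical cascade. In step economy the preparation of A7 and the late prenylation should make the route clearly longer.

Key step: step 7

Remark on the chemistry: bromination of 1 is taken to occur at C3, by analogy with the behaviour of other 2-pyranone carboxylic acids. The target is achiral, so no stereochemical assumption is needed.

## Route

Step 1
Reactants: 1 2-oxo-2H-pyran-6-carboxylic acid
Product: 2 3-bromo-2-oxo-2H-pyran-6-carboxylic acid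
Conditions: Br2 (1.1 equiv), AcOH, 60 °C
Reagents that add atoms: bromine, BrBr
Why: Electrophilic bromination of a 2-pyranone; C3 is the terminus of the O1–C6=C5–C4=C3 dienol ether system, whereas C5 is the deactivated β-carbon of the C6 acrylic acid unit and is shielded by the carboxyl, so substitution should occur at C3 as it does in other pyranone carboxylic acids.

Step 2
Reactants: 3 4-bromoresorcinol
Product: 4 1-bromo-2,4-bis(tert-butyldimethylsilyloxy)benzene
Conditions: TBSCl (2.4 equiv), imidazole, DMF, 20 °C
Reagents that add atoms: tert-butyldimethylsilyl chloride, CC(C)(C)[Si](C)(C)Cl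
Why: Imidazole-promoted silylation of both phenols; no selectivity is required, and fluoride-labile ethers are chosen so that the last step needs neither acid nor strong base.

Step 3
Reactants: 4 1-bromo-2,4-bis(tert-butyldimethylsilyloxy)benzene
Product: 5 2-[2,4-bis(tert-butyldimethylsilyloxy)phenyl]-4,4,5,5-tetramethyl-1,3,2-dioxaborolane
Conditions: B2pin2, PdCl2(dppf) (cat.), KOAc, dioxane, 85 °C
Reagents that add atoms: bis(pinacolato)diboron, CC1(C)OB(OC1(C)C)B1OC(C)(C)C(C)(C)O1
Why: Miyaura borylation (zerovalent palladium inserts into C–Br, acetate-assisted transmetalation with the diboron); it avoids an aryllithium, which would undergo retro-Brook O-to-C silyl migration from the ortho silyl ether, and gives a pinacol ester that resists protodeboronation better than the free boronic acid.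

Step 4
Reactants: 2 3-bromo-2-oxo-2H-pyran-6-carboxylic acid; 5 2-[2,4-bis(tert-butyldimethylsilyloxy)phenyl]-4,4,5,5-tetramethyl-1,3,2-dioxaborolane
Product: 6 3-[2,4-bis(tert-butyldimethylsilyloxy)phenyl]-2-oxo-2H-pyran-6-carboxylic acid
Conditions: PdCl2(dppf) (cat.), K3PO4 (3 equiv), dioxane/H2O (10:1), 60 °C; work-up at pH 4
Reagents that add atoms: none
Why: Suzuki–Miyaura coupling; the C3–Br bond is that of an α-bromo enoate and should add readily to zerovalent palladium, while the carboxylate form makes the pyranone less electrophilic toward hydroxide and the mild phosphate base spares the aryl silyl ethers.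

Step 5
Reactants: 6 3-[2,4-bis(tert-butyldimethylsilyloxy)phenyl]-2-oxo-2H-pyran-6-carboxylic acid
Product: 8 3-[2,4-bis(tert-butyldimethylsilyloxy)phenyl]-6-(2-diazoacetyl)-2H-pyran-2-one, via acid chloride 7 (not isolated)
Conditions: (COCl)2, DMF (cat.), CH2Cl2, 0 to 20 °C; evaporate; Me3SiCHN2 (2 equiv), THF/MeCN (1:1), 0 to 20 °C
Reagents that add atoms: (trimethylsilyl)diazomethane, C[Si](C)(C)C=[N+]=[N-]; oxalyl chloride, O=C(Cl)C(=O)Cl (chlorine of 7 only)
Why: Acid chloride formation followed by C-acylation of a diazoalkane, the first stage of an Arndt–Eistert sequence; chloride removes the silyl group from the acylated intermediate, so no HCl is set free in the second stage, and the non-explosive silyl reagent replaces diazomethane.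

Step 6
Reactants: 9 2-chloro-1,1-dimethoxyethane (chloroacetaldehyde dimethyl acetal); 10 1-bromo-3-methylbut-2-ene (prenyl bromide)
Product: 12 1-methoxy-5-methylhex-4-en-1-yne, via sodium methoxyacetylide 11 (not isolated)
Conditions: NaNH2 (3.0 equiv), liquid NH3, −33 °C; then 10, −33 °C; NH4Cl, pentane work-up
Reagents that add atoms: none
Why: Two base-induced eliminations (HCl, then MeOH) and deprotonation give the alkoxyacetylide, which is C-alkylated by SN2 attack at the primary allylic carbon; the methyl ether is the right choice because a methoxyalkyne has no β-hydrogen and cannot fragment to a ketene by retro-ene reaction when heated in step 7.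

Step 7
Reactants: 8 3-[2,4-bis(tert-butyldimethylsilyloxy)phenyl]-6-(2-diazoacetyl)-2H-pyran-2-one; 12 1-methoxy-5-methylhex-4-en-1-yne
Product: 17 3-[2,4-bis(tert-butyldimethylsilyloxy)phenyl]-5-hydroxy-7-methoxy-6-(3-methylbut-2-enyl)-2H-chromen-2-one, via vinylketene 13 (not isolated), via cyclobutenone 14 (not isolated), via dienylketene 15 (not isolated), via cyclohexadienone 16 (not isolated)
Conditions: 12 (2.5 equiv), hν (440 nm LED), degassed ClCH2CH2Cl, 20 °C; evaporate excess 12; toluene, 80 °C, dark
Reagents that add atoms: none
Why: Danheiser benzannulation in its photochemical Wolff form, the established annulation of α,β-unsaturated and heteroaryl diazoketones with alkoxyalkynes, here with the C5=C6 bond of the 2-pyranone as the vinyl unit. Excitation of the diazo chromophore at 440 nm, where neither the pyranone nor the coumarin product is expected to absorb appreciably, expels N2 with a concerted 1,2-shift of pyranone C6 from the carbonyl to the diazo carbon (C8–C8a) and gives vinylketene 13. The nucleophilic, prenyl-bearing carbon of 12 attacks the ketene carbonyl carbon and the methoxy-bearing carbon closes onto the ketene CH, a regiospecific [2+2] cycloaddition that forms C5–C6 and C7–C8 in cyclobutenone 14. At 80 °C 14 opens by a conrotatory 4π process to dienylketene 15; the opening is reversible, so material is drained through the isomer in which the pyranone lies cis to the ketene carbon. Ring A then closes by a thermal disrotatory 6π electrocyclization of the ketene carbon onto pyranone C5 (C4a–C5), and dienone 16 aromatizes by a proton shift from C4a to oxygen. No stereocentre survives (the sp3 carbons of 14 and 16 are transient and racemic); the only selectivity needed is the orientation of the alkyne, which the polarization of the ynol ether secures, and the preference of the ketene for the electron-rich triple bond over the trisubstituted prenyl alkene. Excess 12 is removed before heating so that the new phenol meets neither the ynol ether nor unconsumed ketene.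

Step 8
Reactants: 17 3-[2,4-bis(tert-butyldimethylsilyloxy)phenyl]-5-hydroxy-7-methoxy-6-(3-methylbut-2-enyl)-2H-chromen-2-one
Product: 18 3-(2,4-dihydroxyphenyl)-5-hydroxy-7-methoxy-6-(3-methylbut-2-enyl)-2H-chromen-2-one
Conditions: Bu4NF (2.5 equiv), AcOH (2.5 equiv), THF, 0 °C
Reagents that add atoms: none
Why: Fluoride-induced cleavage of the two aryl silyl ethers; the acetic acid buffer keeps the phenols protonated, so the lactone is not opened and the prenyl–phenol pair sees no acid strong enough to cyclize it.

## Compound list

1 | 2-oxo-2H-pyran-6-carboxylic acid | O=C(O)c1cccc(=O)o1 | starting material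
2 | 3-bromo-2-oxo-2H-pyran-6-carboxylic acid | O=C(O)c1ccc(Br)c(=O)o1 | intermediate
3 | 4-bromoresorcinol (4-bromobenzene-1,3-diol) | Oc1ccc(Br)c(O)c1 | starting material
4 | 1-bromo-2,4-bis(tert-butyldimethylsilyloxy)benzene | CC(C)(C)[Si](C)(C)Oc1ccc(Br)c(O[Si](C)(C)C(C)(C)C)c1 | intermediate
5 | 2-[2,4-bis(tert-butyldimethylsilyloxy)phenyl]-4,4,5,5-tetramethyl-1,3,2-dioxaborolane | CC(C)(C)[Si](C)(C)Oc1ccc(B2OC(C)(C)C(C)(C)O2)c(O[Si](C)(C)C(C)(C)C)c1 | intermediate
6 | 3-[2,4-bis(tert-butyldimethylsilyloxy)phenyl]-2-oxo-2H-pyran-6-carboxylic acid | O=C(O)c1ccc(-c2ccc(O[Si](C)(C)C(C)(C)C)cc2O[Si](C)(C)C(C)(C)C)c(=O)o1 | intermediate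
7 | 3-[2,4-bis(tert-butyldimethylsilyloxy)phenyl]-2-oxo-2H-pyran-6-carbonyl chloride | O=C(Cl)c1ccc(-c2ccc(O[Si](C)(C)C(C)(C)C)cc2O[Si](C)(C)C(C)(C)C)c(=O)o1 | intermediate
8 | 3-[2,4-bis(tert-butyldimethylsilyloxy)phenyl]-6-(2-diazoacetyl)-2H-pyran-2-one | [N-]=[N+]=CC(=O)c1ccc(-c2ccc(O[Si](C)(C)C(C)(C)C)cc2O[Si](C)(C)C(C)(C)C)c(=O)o1 | intermediate
9 | 2-chloro-1,1-dimethoxyethane (chloroacetaldehyde dimethyl acetal) | COC(CCl)OC | starting material
10 | 1-bromo-3-methylbut-2-ene (prenyl bromide) | CC(C)=CCBr | starting material
11 | sodium methoxyacetylide | [Na+].[C-]#COC | intermediate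
12 | 1-methoxy-5-methylhex-4-en-1-yne | COC#CCC=C(C)C | intermediate
13 | 3-[2,4-bis(tert-butyldimethylsilyloxy)phenyl]-6-(2-oxoethenyl)-2H-pyran-2-one | O=C=Cc1ccc(-c2ccc(O[Si](C)(C)C(C)(C)C)cc2O[Si](C)(C)C(C)(C)C)c(=O)o1 | intermediate
14 | 3-[2,4-bis(tert-butyldimethylsilyloxy)phenyl]-6-[2-methoxy-3-(3-methylbut-2-enyl)-4-oxocyclobut-2-en-1-yl]-2H-pyran-2-one (racemic) | COC1=C(CC=C(C)C)C(=O)C1c1ccc(-c2ccc(O[Si](C)(C)C(C)(C)C)cc2O[Si](C)(C)C(C)(C)C)c(=O)o1 | intermediate
15 | 3-[2,4-bis(tert-butyldimethylsilyloxy)phenyl]-6-[(1E)-2-methoxy-6-methyl-3-(oxomethylidene)hepta-1,5-dien-1-yl]-2H-pyran-2-one (pyranone cis to the ketene carbon) | O=C=C(CC=C(C)C)/C(OC)=C\c1ccc(-c2ccc(O[Si](C)(C)C(C)(C)C)cc2O[Si](C)(C)C(C)(C)C)c(=O)o1 | intermediate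
16 | 3-[2,4-bis(tert-butyldimethylsilyloxy)phenyl]-7-methoxy-6-(3-methylbut-2-enyl)-4aH-chromene-2,5-dione (racemic at C4a) | COC1=C(CC=C(C)C)C(=O)C2C=C(-c3ccc(O[Si](C)(C)C(C)(C)C)cc3O[Si](C)(C)C(C)(C)C)C(=O)OC2=C1 | intermediate
17 | 3-[2,4-bis(tert-butyldimethylsilyloxy)phenyl]-5-hydroxy-7-methoxy-6-(3-methylbut-2-enyl)-2H-chromen-2-one | COc1cc2oc(=O)c(-c3ccc(O[Si](C)(C)C(C)(C)C)cc3O[Si](C)(C)C(C)(C)C)cc2c(O)c1CC=C(C)C | intermediate
18 | 3-(2,4-dihydroxyphenyl)-5-hydroxy-7-methoxy-6-(3-methylbut-2-enyl)-2H-chromen-2-one | COc1cc2oc(=O)c(-c3ccc(O)cc3O)cc2c(O)c1CC=C(C)C | target

## Step count and least certain steps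

Total: 8 steps. Longest linear sequence: 6 steps (steps 2, 3, 4, 5, 7, 8, from 3 to 18).

**Step 7 (key step).** A 2-pyranone has not yet served as the vinyl partner, and two things are most likely to go wrong. Light may be absorbed by the pyranone of 8 or the coumarin of 17 and lead to electrocyclic or dimerization photochemistry. Ketene 13 may also be consumed by dimerization or by acylating the phenol of 17 before it meets the alkyne. The fallback makes the same ketene without light. It sets out from 8 and comes back at 17. Wolff rearrangement of 8 catalysed by AgO2CPh with Et3N in aqueous dioxane (the second stage of an Arndt–Eistert homologation) should give 2-{3-[2,4-bis(tert-butyldimethylsilyloxy)phenyl]-2-oxo-2H-pyran-6-yl}acetic acid F1. Oxalyl chloride converts this into 2-{3-[2,4-bis(tert-butyldimethylsilyloxy)phenyl]-2-oxo-2H-pyran-6-yl}acetyl chloride F2. Slow addition of Et3N to F2 and excess 12 in toluene at 20 °C generates 13 by dehydrochlorination in the dark, and 13 is taken up as 14. Heating at 80 °C then leads through 15 and 16 to 17.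

**Step 1.** Bromine may attack C5 as well as C3, or brominate twice, and free acids can only be separated by crystallization. The fallback sets out from 1 and comes back at 2. Esterification (MeOH, H2SO4 cat.) gives methyl 2-oxo-2H-pyran-6-carboxylate F3. Bromine addition in CH2Cl2 followed by Et3N-induced loss of HBr, an addition–elimination in place of direct substitution, gives methyl 3-bromo-2-oxo-2H-pyran-6-carboxylate F4, which can be freed of any isomer by chromatography. Hydrolysis in aqueous HCl/dioxane at 80 °C then gives 2; acid is used because hydroxide would open the lactone.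

**Step 4.** Protodeboronation of the electron-rich, ortho-silyloxy boronate may outrun transmetalation, and the aqueous base may strip the aryl silyl ethers or open the lactone. The fallback is a base-free, water-free coupling. It sets out from 4 and comes back at 6. Stannylation of 4 with hexabutylditin and Pd(PPh3)4 in toluene at 110 °C gives tributyl[2,4-bis(tert-butyldimethylsilyloxy)phenyl]stannane F5. Stille coupling of F5 with 2, held as its diisopropylethylammonium salt, with Pd(PPh3)4 and CuI in DMF at 60 °C, gives 6 after work-up at pH 4.

**Step 5.** The diazoalkane may add as a 1,3-dipole to the electron-poor double bonds of the pyranone in competition with acylation, and HCl from the chlorination may loosen a silyl ether or turn the product into a chloromethyl ketone. The fallback avoids diazoalkanes. It sets out from 7 and comes back at 8. Negishi acylation of 7 with MeZnCl and Pd(PPh3)4 (cat.) in THF at 0 °C gives 6-acetyl-3-[2,4-bis(tert-butyldimethylsilyloxy)phenyl]-2H-pyran-2-one F6. Enolization with LiN(SiMe3)2 at −78 °C and trifluoroacetylation with CF3CO2CH2CF3 give 1-{3-[2,4-bis(tert-butyldimethylsilyloxy)phenyl]-2-oxo-2H-pyran-6-yl}-4,4,4-trifluorobutane-1,3-dione F7. Detrifluoroacetylative diazo transfer with 4-acetamidobenzenesulfonyl azide, Et3N and water in MeCN then gives 8.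

**Step 6.** Surplus amide may move the skipped enyne of 12 into allenic or conjugated isomers, and ammonia or SN2' attack may consume 10. The fallback makes the acetylide with an organolithium at low temperature. It sets out from 10, with commercial trichloroethylene and methanol, and comes back at 12. KH, MeOH and trichloroethylene in THF give (E)-1,2-dichloro-1-methoxyethene F8. n-BuLi (2.2 equiv) in THF at −78 °C converts F8 into lithium methoxyacetylide F9, which is alkylated with 10 in THF/DMPU at −40 °C to give 12.

## Further compounds

F1 | step 7 | 2-{3-[2,4-bis(tert-butyldimethylsilyloxy)phenyl]-2-oxo-2H-pyran-6-yl}acetic acid | O=C(O)Cc1ccc(-c2ccc(O[Si](C)(C)C(C)(C)C)cc2O[Si](C)(C)C(C)(C)C)c(=O)o1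
F2 | step 7 | 2-{3-[2,4-bis(tert-butyldimethylsilyloxy)phenyl]-2-oxo-2H-pyran-6-yl}acetyl chloride | O=C(Cl)Cc1ccc(-c2ccc(O[Si](C)(C)C(C)(C)C)cc2O[Si](C)(C)C(C)(C)C)c(=O)o1
F3 | step 1 | methyl 2-oxo-2H-pyran-6-carboxylate | COC(=O)c1cccc(=O)o1
F4 | step 1 | methyl 3-bromo-2-oxo-2H-pyran-6-carboxylate | COC(=O)c1ccc(Br)c(=O)o1
F5 | step 4 | tributyl[2,4-bis(tert-butyldimethylsilyloxy)phenyl]stannane | CCCC[Sn](CCCC)(CCCC)c1ccc(O[Si](C)(C)C(C)(C)C)cc1O[Si](C)(C)C(C)(C)C
F6 | step 5 | 6-acetyl-3-[2,4-bis(tert-butyldimethylsilyloxy)phenyl]-2H-pyran-2-one | CC(=O)c1ccc(-c2ccc(O[Si](C)(C)C(C)(C)C)cc2O[Si](C)(C)C(C)(C)C)c(=O)o1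
F7 | step 5 | 1-{3-[2,4-bis(tert-butyldimethylsilyloxy)phenyl]-2-oxo-2H-pyran-6-yl}-4,4,4-trifluorobutane-1,3-dione | O=C(CC(=O)C(F)(F)F)c1ccc(-c2ccc(O[Si](C)(C)C(C)(C)C)cc2O[Si](C)(C)C(C)(C)C)c(=O)o1
F8 | step 6 | (E)-1,2-dichloro-1-methoxyethene | CO/C(Cl)=C\Cl
F9 | step 6 | lithium methoxyacetylide | [Li+].[C-]#COC
A1 | alternative 1 | (E)-3-[2,4-bis(methoxymethoxy)phenyl]-1-[2-hydroxy-4-methoxy-6-(methoxymethoxy)phenyl]prop-2-en-1-one | COCOc1ccc(/C=C/C(=O)c2c(O)cc(OC)cc2OCOC)c(OCOC)c1
A2 | alternative 1 | 3-(2,4-dihydroxyphenyl)-5-hydroxy-7-methoxy-4H-chromen-4-one | COc1cc(O)c2c(c1)occ(-c1ccc(O)cc1O)c2=O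
A3 | alternative 2 | 5-methoxy-3-[(4-methoxyphenyl)methoxy]-2-(trimethylsilyl)phenyl trifluoromethanesulfonate | COc1cc(OCc2ccc(OC)cc2)c([Si](C)(C)C)c(OS(=O)(=O)C(F)(F)F)c1
A4 | alternative 2 | N,N-dimethylformamide | CN(C)C=O
A5 | alternative 2 | methyl 2-[2,4-bis(methoxymethoxy)phenyl]acetate | COCOc1ccc(CC(=O)OC)c(OCOC)c1
A6 | alternative 2 | 3-[2,4-bis(methoxymethoxy)phenyl]-7-methoxy-5-[(4-methoxyphenyl)methoxy]-2H-chromen-2-one | COc1cc2oc(=O)c(-c3ccc(OCOC)cc3OCOC)cc2c(OCc2ccc(OC)cc2)c1
A7 | alternative 3 | 3-(tert-butyldimethylsilyloxy)-5-methoxy-2-vinylphenyl 2-[2,4-bis(methoxymethoxy)phenyl]prop-2-enoate | C=Cc1c(OC(=O)C(=C)c2ccc(OCOC)cc2OCOC)cc(OC)cc1O[Si](C)(C)C(C)(C)C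
A8 | alternative 3 | 3-[2,4-bis(methoxymethoxy)phenyl]-5-(tert-butyldimethylsilyloxy)-7-methoxy-2H-chromen-2-one | COc1cc2oc(=O)c(-c3ccc(OCOC)cc3OCOC)cc2c(O[Si](C)(C)C(C)(C)C)c1
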